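Both outer rings are disconnected at C1–C6 and C2–C3, which leads back to two OCH2CHO arms on the central ring and two molecules of methyl vinyl ketone. The key step exploits that each outer ring is a hydroquinone monoether, with the ether oxygen on C1 para to the hydroxyl on C4, and is thus the aromatised form of a 4-aryloxycyclohex-2-enone. One two-directional Michael/aldol annulation closes both carbocycles at once. Its precursor is a hexasubstituted benzene that already carries both central bromines, the two central hydroxyls masked as methyl ethers, and the two aryloxyacetaldehyde arms.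

Key step: step 5

Remark on the chemistry: the target SMILES holds no stereocentre and no defined stereo-axis, so the compound is achiral and no step needs stereocontrol. The central methyl ethers are kept until the end because the central ring is a hydroquinone that bromine would otherwise oxidise.

Step 1
Reactants: 1 bromanil (2,3,5,6-tetrabromo-1,4-benzoquinone)
Product: 2 2,5-dibromo-3,6-dimethoxy-1,4-benzoquinone
Conditions: NaOMe (2.05 equiv), MeOH/THF, 0 °C to rt
Reagents that add atoms: sodium methoxide, [Na+].[O-]C
Why: Twofold addition–elimination (nucleophilic vinylic substitution) on a haloquinone, in which the first methoxy group turns its own half into a vinylogous ester, so the second methoxide should enter at the bromide β to the other, still electron-poor carbonyl and give the 2,5-dibromo-3,6-dimethoxy pattern, while two equivalents of base at low temperature guard against a third substitution.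

Step 2
Reactants: 2 2,5-dibromo-3,6-dimethoxy-1,4-benzoquinone
Product: 3 2,5-dibromo-3,6-dimethoxybenzene-1,4-diol
Conditions: Na2S2O4 (excess), EtOAc/H2O, rt, N2
Reagents that add atoms: none
Why: Dithionite reduction of a quinone to its hydroquinone is a standard two-electron reduction that leaves aryl bromides and methyl ethers untouched.

Step 3
Reactants: 3 2,5-dibromo-3,6-dimethoxybenzene-1,4-diol; 4 bromoacetaldehyde diethyl acetal (2.6 equiv)
Product: 5 1,4-dibromo-2,5-bis(2,2-diethoxyethoxy)-3,6-dimethoxybenzene
Conditions: Cs2CO3, Bu4NI (cat.), degassed DMF, 100 °C, N2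
Reagents that add atoms: none
Why: Williamson ether synthesis in which the phenoxides, made more acidic by the ortho bromines, displace the primary bromide by SN2 with help from iodide catalysis and heat, while exclusion of air keeps the hydroquinone dianion from reverting to the quinone.

Step 4
Reactants: 5 1,4-dibromo-2,5-bis(2,2-diethoxyethoxy)-3,6-dimethoxybenzene
Product: 6 2,2'-[(2,5-dibromo-3,6-dimethoxy-1,4-phenylene)bis(oxy)]diacetaldehyde
Conditions: 2 M aq. HCl, THF, 50 °C; crude product used at once
Reagents that add atoms: water, O
Why: Acid-catalysed acetal hydrolysis, in which the benzofuran cyclisation that aryloxyacetaldehyde acetals often undergo in acid cannot occur because both positions ortho to each ether oxygen are substituted.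

Step 5
Reactants: 6 2,2'-[(2,5-dibromo-3,6-dimethoxy-1,4-phenylene)bis(oxy)]diacetaldehyde; 7 methyl vinyl ketone
Product: 10 4,4'-[(2,5-dibromo-3,6-dimethoxy-1,4-phenylene)bis(oxy)]bis(cyclohex-2-en-1-one) (stereoisomer mixture), via bis(5-oxohexanal) Michael adduct 8 (not isolated), via bis(3-hydroxycyclohexanone) aldol 9 (not isolated)
Conditions: 7 (3 equiv), α,α-diphenylprolinol TMS ether (20 mol %, either enantiomer or racemate), ethyl 3,4-dihydroxybenzoate (20 mol %), CH2Cl2, 0 °C to rt; then LiOH·H2O (0.5 equiv), i-PrOH, rt
Reagents that add atoms: none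
Why: The secondary amine condenses with each aldehyde to an enamine whose nucleophilic carbon (future C1, bearing the aryloxy oxygen) adds to the terminal carbon of the enone (future C6), and iminium hydrolysis returns the catalyst; base then forms the methyl-ketone enolate (future C3), which adds to the aldehyde carbon (future C2) and loses water by E1cB to give the conjugated enone. The closest known reaction type is the amine-catalysed Michael addition of aldehydes to methyl vinyl ketone followed by intramolecular aldol condensation, a Robinson-type route to 4-substituted cyclohex-2-enones. Each of the two rings closes by a 6-(enolendo)-exo-trig aldol, since the alternative enolate/carbonyl pairings would give four-membered rings. The CH–OAr centre of each ring is set in the Michael step by the enamine face that attacks and can epimerise in the base stage, so a stereoisomer mixture is expected, which does not matter because both centres become sp2 in step 6. The step needs C–C bond formation at the aldehyde α-carbon in preference to self-condensation of ketone or aldehyde; the bulky amine should form an enamine only with the aldehyde, the catechol hydrogen-bond donor activates the enone, and the 2,6-disubstituted aryloxy group shields the aldehyde carbonyl from intermolecular aldol attack. A mild, substoichiometric base at room temperature is chosen so that the allylic aryloxide on C1 is not expelled and the double bond stays in conjugation.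

Step 6
Reactants: 10 4,4'-[(2,5-dibromo-3,6-dimethoxy-1,4-phenylene)bis(oxy)]bis(cyclohex-2-en-1-one)
Product: 13 4,4'-[(2,5-dibromo-3,6-dimethoxy-1,4-phenylene)bis(oxy)]bis(2,6-dibromophenol), via bis(6-bromocyclohex-2-enone) 11 (not isolated), via bis(4-hydroxyphenyl) ether 12 (not isolated)
Conditions: Br2 (6.3 equiv), NaOAc (9 equiv), AcOH/CH2Cl2, 0 °C to 40 °C
Reagents that add atoms: bromine, BrBr
Why: Bromination of the ketone enol at C5 and loss of HBr across C5–C6 give a 4H-cyclohexa-2,5-dienone that tautomerises to the phenol (bromine-mediated dehydrogenative aromatisation of a cyclohexenone), after which electrophilic aromatic substitution ortho to the new hydroxyl puts bromine on C3 and C5, while the acetate buffer takes up HBr so that the C1 aryloxide is not expelled and the fully substituted, methyl-capped central ring has no position to react.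

Step 7
Reactants: 13 4,4'-[(2,5-dibromo-3,6-dimethoxy-1,4-phenylene)bis(oxy)]bis(2,6-dibromophenol)
Product: 14 4,4'-[(2,5-dibromo-3,6-dimethoxy-1,4-phenylene)bis(oxy)]bis(2,3,6-tribromophenol)
Conditions: Br2 (2.2 equiv), anhydrous AcOH, rt to 50 °C
Reagents that add atoms: bromine, BrBr
Why: Electrophilic aromatic bromination at the only free carbons, C2 and C6, which lie ortho to the activating ether oxygen and are equivalent within each ring so that either gives the same product, while the first bromine deactivates and crowds the ring enough that stoichiometry should stop the reaction at one bromine per ring.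

Step 8
Reactants: 14 4,4'-[(2,5-dibromo-3,6-dimethoxy-1,4-phenylene)bis(oxy)]bis(2,3,6-tribromophenol)
Product: 15 3,6-dibromo-2,5-bis(2,3,5-tribromo-4-hydroxyphenoxy)benzene-1,4-diol (CNP0163357.0)
Conditions: BBr3 (8 equiv), CH2Cl2, −78 °C to rt; H2O quench, aq. Na2S2O4 wash, N2
Reagents that add atoms: none
Why: Lewis-acid demethylation of aryl methyl ethers with BBr3 (bromide attacks the methyl group of the boron-complexed ether) cleaves the two hindered methoxy groups while diaryl ethers and aryl bromides are inert, and the reductive work-up keeps the freed central hydroquinone from oxidising to the quinone.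

Compound list
1 | bromanil (2,3,5,6-tetrabromo-1,4-benzoquinone) | O=C1C(Br)=C(Br)C(=O)C(Br)=C1Br | starting material
2 | 2,5-dibromo-3,6-dimethoxy-1,4-benzoquinone | O=C1C(Br)=C(OC)C(=O)C(Br)=C1OC | intermediate
3 | 2,5-dibromo-3,6-dimethoxybenzene-1,4-diol | Oc1c(OC)c(Br)c(O)c(OC)c1Br | intermediate
4 | bromoacetaldehyde diethyl acetal (2-bromo-1,1-diethoxyethane) | CCOC(CBr)OCC | starting material
5 | 1,4-dibromo-2,5-bis(2,2-diethoxyethoxy)-3,6-dimethoxybenzene | CCOC(OCC)COc1c(OC)c(Br)c(OCC(OCC)OCC)c(OC)c1Br | intermediate
6 | 2,2'-[(2,5-dibromo-3,6-dimethoxy-1,4-phenylene)bis(oxy)]diacetaldehyde | O=CCOc1c(OC)c(Br)c(OCC=O)c(OC)c1Br | intermediate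
7 | methyl vinyl ketone (but-3-en-2-one) | CC(=O)C=C | starting material
8 | 2,2'-[(2,5-dibromo-3,6-dimethoxy-1,4-phenylene)bis(oxy)]bis(5-oxohexanal), stereoisomer mixture, formed in the flask in step 5 | CC(=O)CCC(C=O)Oc1c(OC)c(Br)c(OC(C=O)CCC(C)=O)c(OC)c1Br | intermediate
9 | 4,4'-[(2,5-dibromo-3,6-dimethoxy-1,4-phenylene)bis(oxy)]bis(3-hydroxycyclohexan-1-one), stereoisomer mixture, formed in the flask in step 5 | O=C1CC(O)C(Oc2c(OC)c(Br)c(OC3CCC(=O)CC3O)c(OC)c2Br)CC1 | intermediate
10 | 4,4'-[(2,5-dibromo-3,6-dimethoxy-1,4-phenylene)bis(oxy)]bis(cyclohex-2-en-1-one), stereoisomer mixture | O=C1C=CC(Oc2c(OC)c(Br)c(OC3C=CC(=O)CC3)c(OC)c2Br)CC1 | intermediate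
11 | 4,4'-[(2,5-dibromo-3,6-dimethoxy-1,4-phenylene)bis(oxy)]bis(6-bromocyclohex-2-en-1-one), stereoisomer mixture, formed in the flask in step 6 | O=C1C=CC(Oc2c(OC)c(Br)c(OC3C=CC(=O)C(Br)C3)c(OC)c2Br)CC1Br | intermediate
12 | 4,4'-[(2,5-dibromo-3,6-dimethoxy-1,4-phenylene)bis(oxy)]diphenol, formed in the flask in step 6 | Oc1ccc(Oc2c(OC)c(Br)c(Oc3ccc(O)cc3)c(OC)c2Br)cc1 | intermediate
13 | 4,4'-[(2,5-dibromo-3,6-dimethoxy-1,4-phenylene)bis(oxy)]bis(2,6-dibromophenol) | Oc1c(Br)cc(Oc2c(OC)c(Br)c(Oc3cc(Br)c(O)c(Br)c3)c(OC)c2Br)cc1Br | intermediate
14 | 4,4'-[(2,5-dibromo-3,6-dimethoxy-1,4-phenylene)bis(oxy)]bis(2,3,6-tribromophenol) | Oc1c(Br)cc(Oc2c(OC)c(Br)c(Oc3cc(Br)c(O)c(Br)c3Br)c(OC)c2Br)c(Br)c1Br | intermediate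
15 | 3,6-dibromo-2,5-bis(2,3,5-tribromo-4-hydroxyphenoxy)benzene-1,4-diol (CNP0163357.0), achiral | Oc1c(Br)cc(Oc2c(O)c(Br)c(Oc3cc(Br)c(O)c(Br)c3Br)c(O)c2Br)c(Br)c1Br | target

Total step count: 8
Longest linear sequence: 8 steps (1 to 15)

Steps most likely to fail

Step 5. The hindered, oxygen-substituted enamine may add too slowly at one or both ends, so that polymerisation of the enone or self-condensation of the dialdehyde takes over. The aryloxide may also be lost from C1, or the double bond may migrate, during the base stage. The fallback sets out from 3 and abandons ring construction for arylation. SNAr of 3 with 4-fluorobenzaldehyde (K2CO3, DMAc, 130 °C, N2) should give 4,4'-[(2,5-dibromo-3,6-dimethoxy-1,4-phenylene)bis(oxy)]dibenzaldehyde F1. Baeyer–Villiger (Dakin-type) oxidation with mCPBA in CH2Cl2 should give the bis(aryl formate) F2, and methanolysis (K2CO3, MeOH) the bis-phenol 12. Bromine (4.2 equiv, NaOAc, AcOH) then carries 12 on, and the fallback comes back to the route at 13.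

Step 6. Acid-promoted expulsion of the central aryloxide from C1 of an enol or dienol intermediate may compete with dehydrobromination, or one ring may stop at a bromo-ketone stage. The fallback sets out from 10 and aromatises without acid. Kinetic deprotonation at C5 (LiHMDS, THF, −78 °C) and trapping with PhSeCl should give the bis[6-(phenylselanyl)cyclohex-2-enone] F3. Oxidation (H2O2, pyridine, CH2Cl2, 0 °C) should give the bis(selenoxide) F4, whose syn-elimination leads to the dienone and, by tautomerisation, to 12. Bromine (4.2 equiv, NaOAc, AcOH) then gives 13, where the fallback comes back to the route.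

Step 7. Bromine may attack C1 ipso (para to the free hydroxyl) and oxidatively cleave the diaryl ether, or a second bromination at the remaining C–H may not be held back. The fallback sets out from 13 and masks the outer phenols first. Methylation (MeI, K2CO3, acetone) should give the tetramethyl ether F5. Bromination of this anisole-type substrate (Br2 2.2 equiv, cat. FeBr3, CH2Cl2) should give the octabromo tetramethyl ether F6. The BBr3 conditions of step 8, with a larger excess, then remove all four methyl groups, and the fallback comes back to the route at 15.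

Further compounds
F1 | step 5 | 4,4'-[(2,5-dibromo-3,6-dimethoxy-1,4-phenylene)bis(oxy)]dibenzaldehyde | O=Cc1ccc(Oc2c(OC)c(Br)c(Oc3ccc(C=O)cc3)c(OC)c2Br)cc1
F2 | step 5 | [(2,5-dibromo-3,6-dimethoxy-1,4-phenylene)bis(oxy)]di-4,1-phenylene diformate | O=COc1ccc(Oc2c(OC)c(Br)c(Oc3ccc(OC=O)cc3)c(OC)c2Br)cc1
F3 | step 6 | 4,4'-[(2,5-dibromo-3,6-dimethoxy-1,4-phenylene)bis(oxy)]bis[6-(phenylselanyl)cyclohex-2-en-1-one], stereoisomer mixture | O=C1C=CC(Oc2c(OC)c(Br)c(OC3C=CC(=O)C([Se]c4ccccc4)C3)c(OC)c2Br)CC1[Se]c1ccccc1
F4 | step 6 | 4,4'-[(2,5-dibromo-3,6-dimethoxy-1,4-phenylene)bis(oxy)]bis[6-(phenylseleninyl)cyclohex-2-en-1-one], stereoisomer mixture | O=C1C=CC(Oc2c(OC)c(Br)c(OC3C=CC(=O)C([Se](=O)c4ccccc4)C3)c(OC)c2Br)CC1[Se](=O)c1ccccc1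
F5 | step 7 | 1,4-dibromo-2,5-bis(3,5-dibromo-4-methoxyphenoxy)-3,6-dimethoxybenzene | COc1c(Br)cc(Oc2c(OC)c(Br)c(Oc3cc(Br)c(OC)c(Br)c3)c(OC)c2Br)cc1Br
F6 | step 7 | 1,4-dibromo-2,5-dimethoxy-3,6-bis(2,3,5-tribromo-4-methoxyphenoxy)benzene | COc1c(Br)cc(Oc2c(OC)c(Br)c(Oc3cc(Br)c(OC)c(Br)c3Br)c(OC)c2Br)c(Br)c1Br
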